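**Strategy**

The route rests on closing ring C at the C3–C4 bond. The C4 carbonyl of the flavanone is the formyl carbon of a ring A salicylaldehyde, and C2 and C3 are the two carbons of a 1-arylvinyl ether carried on O1. A rhodium-catalysed enantioselective 6-endo hydroacylation adds the aldehyde C–H bond across this enol ether, so one isomerisation builds ring C, the C4 ketone, the C3 methylene and the 2S stereocentre. The precursor, a 2-(1-arylvinyloxy)benzaldehyde, is assembled by esterifying the ring A phenol with the ring B benzoic acid and methylenating the ester carbonyl. The 2R side-chain carbinol comes from Shi epoxidation and epoxide-to-allylic-alcohol isomerisation of a prenyl group.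

Key step: step 13

Remark: 1,3-bis(methoxymethoxy)benzene is taken as purchasable (otherwise one step from resorcinol), and in step 13 the ligand antipode that delivers 2S is to be used.

**Route**

Step 1
Reactants: 1 1,3-bis(methoxymethoxy)benzene; 2 prenyl bromide (1-bromo-3-methylbut-2-ene)
Product: 4 2-(3-methylbut-2-en-1-yl)-1,3-bis(methoxymethoxy)benzene, via 2-lithio-1,3-bis(methoxymethoxy)benzene 3 (not isolated)
Conditions: n-BuLi, THF, 0 °C → rt; CuI (10 mol %), then 2, –20 °C → rt
Reagents that add atoms: none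
Why: Cooperative directed ortho-metalation places lithium at C2 between the two MOM ethers, and copper-catalysed SN2 allylation of the aryllithium with the primary allylic bromide should give the linear prenyl arene.

Step 2
Reactants: 4 2-(3-methylbut-2-en-1-yl)-1,3-bis(methoxymethoxy)benzene
Product: 5 (3R)-3-{[2,6-bis(methoxymethoxy)phenyl]methyl}-2,2-dimethyloxirane
Conditions: D-fructose-derived Shi ketone (30 mol %), Oxone (2KHSO5·KHSO4·K2SO4), K2CO3, Bu4NHSO4, MeCN/CH2(OMe)2, aq. Na2B4O7 buffer (pH 10.5), 0 °C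
Reagents that add atoms: Oxone, as potassium peroxymonosulfate, [K+].[O-]S(=O)(=O)OO
Why: Shi asymmetric epoxidation, in which the chiral dioxirane attacks the trisubstituted alkene through the spiro transition state that for 2-methylalk-2-enes is expected to deliver the (R)-epoxide, while the MOM ethers tolerate the basic medium.

Step 3
Reactants: 5 (3R)-3-{[2,6-bis(methoxymethoxy)phenyl]methyl}-2,2-dimethyloxirane
Product: 6 (2R)-1-[2,6-bis(methoxymethoxy)phenyl]-3-methylbut-3-en-2-ol
Conditions: Et2AlCl, LiTMP (premixed to Et2Al(TMP)), toluene, 0 °C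
Reagents that add atoms: none
Why: Base-promoted epoxide-to-allylic-alcohol isomerisation, in which the aluminium amide binds the epoxide oxygen and removes a proton from a methyl group of the gem-dimethyl carbon, so the C–O bond at the stereocentre is untouched and the (R) configuration is retained.

Step 4
Reactants: 6 (2R)-1-[2,6-bis(methoxymethoxy)phenyl]-3-methylbut-3-en-2-ol
Product: 7 tert-butyl({(2R)-1-[2,6-bis(methoxymethoxy)phenyl]-3-methylbut-3-en-2-yl}oxy)dimethylsilane
Conditions: TBSCl, imidazole, DMF, rt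
Reagents that add atoms: tert-butyldimethylsilyl chloride, CC(C)(C)[Si](C)(C)Cl
Why: Standard silylation of the secondary allylic alcohol, which protects it against acylation in step 10 and against allylic-alcohol isomerisation by rhodium hydride in step 13.

Step 5
Reactants: 7 tert-butyl({(2R)-1-[2,6-bis(methoxymethoxy)phenyl]-3-methylbut-3-en-2-yl}oxy)dimethylsilane
Product: 9 3-[(2R)-2-(tert-butyldimethylsilyloxy)-3-methylbut-3-en-1-yl]-2,4-bis(methoxymethoxy)benzaldehyde, via ring-lithiated silyl ether 8 (not isolated)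
Conditions: n-BuLi, TMEDA, THF, –20 → 0 °C; DMF, –78 °C → rt; aq. NH4Cl
Reagents that add atoms: N,N-dimethylformamide, CN(C)C=O
Why: MOM-directed ortho-lithiation followed by formylation of the aryllithium with DMF; the two positions ortho to the MOM ethers are equivalent, so a single aldehyde should result.

Step 6
Reactants: 9 3-[(2R)-2-(tert-butyldimethylsilyloxy)-3-methylbut-3-en-1-yl]-2,4-bis(methoxymethoxy)benzaldehyde
Product: 10 3-[(2R)-2-(tert-butyldimethylsilyloxy)-3-methylbut-3-en-1-yl]-2-hydroxy-4-(methoxymethoxy)benzaldehyde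
Conditions: MgBr2·OEt2, Et2O/toluene, 0 °C → rt
Reagents that add atoms: none
Why: Chelation-assisted Lewis-acid cleavage, in which magnesium held between the formyl oxygen and the ortho MOM ether activates only that acetal and leaves the para MOM ether and the TBS ether intact.

Step 7
Reactants: 10 3-[(2R)-2-(tert-butyldimethylsilyloxy)-3-methylbut-3-en-1-yl]-2-hydroxy-4-(methoxymethoxy)benzaldehyde
Product: 11 2-[(2R)-2-(tert-butyldimethylsilyloxy)-3-methylbut-3-en-1-yl]-6-(dimethoxymethyl)-3-(methoxymethoxy)phenol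
Conditions: HC(OMe)3, MeOH, PPTS (cat.), rt; Et3N quench
Reagents that add atoms: trimethyl orthoformate, COC(OC)OC; methanol, CO
Why: Acid-catalysed acetalisation driven by the orthoformate masks the aldehyde, which would otherwise be methylenated in step 11.

Step 8
Reactants: 12 methyl 3,5-dibromo-4-hydroxybenzoate
Product: 13 methyl 3,5-dibromo-4-(methoxymethoxy)benzoate
Conditions: MOMCl, iPr2NEt, CH2Cl2, 0 °C → rt
Reagents that add atoms: chloromethyl methyl ether, COCCl
Why: Williamson-type O-alkylation of the acidic phenol with chloromethyl methyl ether.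

Step 9
Reactants: 13 methyl 3,5-dibromo-4-(methoxymethoxy)benzoate; 14 prenylboronic acid pinacol ester (4,4,5,5-tetramethyl-2-(3-methylbut-2-en-1-yl)-1,3,2-dioxaborolane)
Product: 16 4-(methoxymethoxy)-3,5-bis(3-methylbut-2-en-1-yl)benzoic acid, via methyl 4-(methoxymethoxy)-3,5-bis(3-methylbut-2-en-1-yl)benzoate 15 (not isolated)
Conditions: PdCl2(IPent)(3-chloropyridine) (3 mol %; IPent = 1,3-bis[2,6-di(pentan-3-yl)phenyl]imidazol-2-ylidene), KOH (5 M aq), THF, 70 °C; then MeOH, 60 °C; 1 M HCl to pH 4
Reagents that add atoms: potassium hydroxide, [K+].[OH-]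
Why: Double Suzuki–Miyaura coupling under a bulky NHC–palladium catalyst that transfers the allyl group through its alpha carbon to give linear prenyl groups, after which the aqueous hydroxide saponifies the methyl ester in the same flask.

Step 10
Reactants: 11 2-[(2R)-2-(tert-butyldimethylsilyloxy)-3-methylbut-3-en-1-yl]-6-(dimethoxymethyl)-3-(methoxymethoxy)phenol; 16 4-(methoxymethoxy)-3,5-bis(3-methylbut-2-en-1-yl)benzoic acid
Product: 17 2-[(2R)-2-(tert-butyldimethylsilyloxy)-3-methylbut-3-en-1-yl]-6-(dimethoxymethyl)-3-(methoxymethoxy)phenyl 4-(methoxymethoxy)-3,5-bis(3-methylbut-2-en-1-yl)benzoate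
Conditions: DCC, DMAP (cat.), CH2Cl2, 0 °C → rt
Reagents that add atoms: none
Why: Steglich esterification; the phenol is the only free hydroxyl group, and DMAP acyl transfer should overcome its two ortho substituents.

Step 11
Reactants: 17 aryl benzoate from step 10
Product: 18 1-(1-{2-[(2R)-2-(tert-butyldimethylsilyloxy)-3-methylbut-3-en-1-yl]-6-(dimethoxymethyl)-3-(methoxymethoxy)phenoxy}vinyl)-4-(methoxymethoxy)-3,5-bis(3-methylbut-2-en-1-yl)benzene
Conditions: Cp2TiMe2, toluene/THF, 65 °C, dark; NaHCO3/MeOH/H2O work-up; basic alumina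
Reagents that add atoms: dimethyltitanocene, C[Ti](C)(C1C=CC=C1)C1C=CC=C1
Why: Petasis methylenation, in which thermally generated Cp2Ti=CH2 undergoes [2+2] cycloaddition and cycloreversion with the aryl ester carbonyl, under neutral conditions that leave the acetal, silyl ether and alkenes alone.

Step 12
Reactants: 18 aryl 1-arylvinyl ether acetal from step 11
Product: 19 3-[(2R)-2-(tert-butyldimethylsilyloxy)-3-methylbut-3-en-1-yl]-4-(methoxymethoxy)-2-({1-[4-(methoxymethoxy)-3,5-bis(3-methylbut-2-en-1-yl)phenyl]vinyl}oxy)benzaldehyde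
Conditions: PPTS (5 mol %), acetone/H2O (10:1), 0 °C; NaHCO3 quench
Reagents that add atoms: water, O
Why: Acid-catalysed acetal hydrolysis; the acetal of this ortho,para-dioxygenated benzaldehyde should ionise far faster than the aryl enol ether is protonated, so buffered mild acid at 0 °C should unmask only the aldehyde.

Step 13
Reactants: 19 2-(1-arylvinyloxy)benzaldehyde from step 12
Product: 20 (2S)-8-[(2R)-2-(tert-butyldimethylsilyloxy)-3-methylbut-3-en-1-yl]-7-(methoxymethoxy)-2-[4-(methoxymethoxy)-3,5-bis(3-methylbut-2-en-1-yl)phenyl]chroman-4-one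
Conditions: [Rh(cod)Cl]2 (2.5 mol %), DTBM-SEGPHOS (5.5 mol %, the enantiomer that delivers 2S), NaB[3,5-(CF3)2C6H3]4 (5 mol %), 1,4-dioxane, 60 °C
Reagents that add atoms: none
Why: Proposed new method: oxidative addition of the aldehyde C–H bond to the cationic monovalent rhodium bisphosphine gives an acyl rhodium hydride (trivalent rhodium), the tethered 1,1-disubstituted enol ether inserts into Rh–H with hydride delivered to C2 and rhodium to the terminal carbon, and C–C reductive elimination from the seven-membered acyl–alkyl rhodacycle forms the C3–C4 bond. The closest known reaction type is the rhodium/chiral bisphosphine-catalysed enantioselective endo hydroacylation of ortho-allylbenzaldehydes and of N-(1-arylvinyl)indole-2-carboxaldehydes that carry 1,1-disubstituted alkenes; an aryl 1-arylvinyl ether has not been shown as the alkene partner. Ring C closes in a 6-endo-trig mode. The new C2 stereocentre is set under catalyst control in the enantio-determining hydride insertion, the alkene face being chosen by the chiral bisphosphine pocket and not by the remote 2R side-chain centre. The step needs endo over exo regioselectivity (exo would give a 2-aryl-2-methylbenzofuran-3-one) and must outrun decarbonylation; 1,1-disubstitution disfavours the tertiary alkyl rhodium required for exo closure, and the ether oxygen of the tether keeps the alkene within reach of rhodium. The prenyl and isopropenyl alkenes are too remote from the acyl rhodium centre to insert intramolecularly, and the absence of Brønsted acid should keep the enol ether from hydrolysing.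

Step 14
Reactants: 20 protected flavanone from step 13
Product: 21 (2S)-7-hydroxy-8-[(2R)-2-hydroxy-3-methylbut-3-en-1-yl]-2-[4-hydroxy-3,5-bis(3-methylbut-2-en-1-yl)phenyl]chroman-4-one
Conditions: HCl (1.25 M in MeOH), THF, 35 °C; NaHCO3 quench
Reagents that add atoms: none
Why: Acid-catalysed transacetalisation of both aryl MOM ethers and methanolysis of the TBS ether in one operation, under conditions kept mild so that neither stereocentre, the allylic alcohol nor the prenyl groups should be engaged.

**Compound list**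

1 | 1,3-bis(methoxymethoxy)benzene | COCOc1cccc(OCOC)c1 | starting material
2 | prenyl bromide | CC(C)=CCBr | starting material
3 | 2-lithio-1,3-bis(methoxymethoxy)benzene | [Li]c1c(OCOC)cccc1OCOC | intermediate
4 | 2-(3-methylbut-2-en-1-yl)-1,3-bis(methoxymethoxy)benzene | COCOc1cccc(OCOC)c1CC=C(C)C | intermediate
5 | (3R)-3-{[2,6-bis(methoxymethoxy)phenyl]methyl}-2,2-dimethyloxirane | CC1(C)O[C@@H]1Cc1c(OCOC)cccc1OCOC | intermediate
6 | (2R)-1-[2,6-bis(methoxymethoxy)phenyl]-3-methylbut-3-en-2-ol | C=C(C)[C@H](O)Cc1c(OCOC)cccc1OCOC | intermediate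
7 | TBS ether of 6 | C=C(C)[C@H](O[Si](C)(C)C(C)(C)C)Cc1c(OCOC)cccc1OCOC | intermediate
8 | ring-lithiated silyl ether (lithium ortho to a MOM ether of 7) | C=C(C)[C@H](O[Si](C)(C)C(C)(C)C)Cc1c(OCOC)ccc([Li])c1OCOC | intermediate
9 | 3-[(2R)-2-(TBSO)-3-methylbut-3-en-1-yl]-2,4-bis(methoxymethoxy)benzaldehyde | C=C(C)[C@H](O[Si](C)(C)C(C)(C)C)Cc1c(OCOC)ccc(C=O)c1OCOC | intermediate
10 | 3-[(2R)-2-(TBSO)-3-methylbut-3-en-1-yl]-2-hydroxy-4-(methoxymethoxy)benzaldehyde | C=C(C)[C@H](O[Si](C)(C)C(C)(C)C)Cc1c(OCOC)ccc(C=O)c1O | intermediate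
11 | 2-[(2R)-2-(TBSO)-3-methylbut-3-en-1-yl]-6-(dimethoxymethyl)-3-(methoxymethoxy)phenol | C=C(C)[C@H](O[Si](C)(C)C(C)(C)C)Cc1c(OCOC)ccc(C(OC)OC)c1O | intermediate
12 | methyl 3,5-dibromo-4-hydroxybenzoate | COC(=O)c1cc(Br)c(O)c(Br)c1 | starting material
13 | methyl 3,5-dibromo-4-(methoxymethoxy)benzoate | COC(=O)c1cc(Br)c(OCOC)c(Br)c1 | intermediate
14 | prenylboronic acid pinacol ester | CC(C)=CCB1OC(C)(C)C(C)(C)O1 | starting material
15 | methyl 4-(methoxymethoxy)-3,5-bis(3-methylbut-2-en-1-yl)benzoate | COC(=O)c1cc(CC=C(C)C)c(OCOC)c(CC=C(C)C)c1 | intermediate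
16 | 4-(methoxymethoxy)-3,5-bis(3-methylbut-2-en-1-yl)benzoic acid | OC(=O)c1cc(CC=C(C)C)c(OCOC)c(CC=C(C)C)c1 | intermediate
17 | aryl benzoate of 11 and 16 | C=C(C)[C@H](O[Si](C)(C)C(C)(C)C)Cc1c(OCOC)ccc(C(OC)OC)c1OC(=O)c1cc(CC=C(C)C)c(OCOC)c(CC=C(C)C)c1 | intermediate
18 | aryl 1-arylvinyl ether, dimethyl acetal | C=C(C)[C@H](O[Si](C)(C)C(C)(C)C)Cc1c(OCOC)ccc(C(OC)OC)c1OC(=C)c1cc(CC=C(C)C)c(OCOC)c(CC=C(C)C)c1 | intermediate
19 | 2-(1-arylvinyloxy)benzaldehyde | C=C(C)[C@H](O[Si](C)(C)C(C)(C)C)Cc1c(OCOC)ccc(C=O)c1OC(=C)c1cc(CC=C(C)C)c(OCOC)c(CC=C(C)C)c1 | intermediate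
20 | (2S)-8-[(2R)-2-(TBSO)-3-methylbut-3-en-1-yl]-7-(methoxymethoxy)-2-[4-(methoxymethoxy)-3,5-diprenylphenyl]chroman-4-one | C=C(C)[C@H](O[Si](C)(C)C(C)(C)C)Cc1c(OCOC)ccc2c1O[C@H](c1cc(CC=C(C)C)c(OCOC)c(CC=C(C)C)c1)CC2=O | intermediate
21 | (2S)-7-hydroxy-8-[(2R)-2-hydroxy-3-methylbut-3-en-1-yl]-2-[4-hydroxy-3,5-bis(3-methylbut-2-en-1-yl)phenyl]chroman-4-one | C=C(C)[C@H](O)Cc1c(O)ccc2c1O[C@H](c1cc(CC=C(C)C)c(O)c(CC=C(C)C)c1)CC2=O | target

**Step count and risks**

Total step count: 14. Longest linear sequence: 12 (steps 1–7, then 10–14); the ring B acid takes 2 steps (8–9).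

Steps most likely to fail:

1. Step 13 (proposed new method). The hydride may insert in the exo sense and lead to the five-membered ketone, the acyl rhodium hydride may decarbonylate before closure, or facial discrimination in the hydride insertion may be poor. The fallback sets out from acid 16 and phenol 10 and comes back at 20; it forms the same C3–C4 bond by known chemistry with C2 set beforehand. Acid 16 is coupled with N,O-dimethylhydroxylamine (EDC, iPr2NEt) to give Weinreb amide F1. Chloromethyllithium (ICH2Cl, MeLi·LiBr, –78 °C) converts it into chloromethyl ketone F2. Asymmetric transfer hydrogenation with RuCl[(R,R)-TsDPEN](p-cymene) in HCO2H/Et3N is expected to give (S)-chlorohydrin F3. Mitsunobu etherification of F3 with phenol 10 (PPh3, DIAD) proceeds with inversion to (R)-ether aldehyde F4. A thiazolium-derived carbene (3-benzyl-5-(2-hydroxyethyl)-4-methylthiazolium chloride, DBU, NaI, 1,4-dioxane) then closes ring C by intramolecular alkylation of the Breslow intermediate, a carbene-catalysed nucleophilic substitution known for salicylaldehyde ethers bearing a leaving group on the ether chain, to give 20; the base is limited to the amount needed to take up HCl so that C2 is not epimerised through ring opening.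

2. Step 12. Protonation of the aryl enol ether may compete with acetal ionisation, with hydrolytic loss of ring B. The fallback sets out from 10 and comes back at 19, carrying the formyl carbon through the methylenation at the alcohol oxidation level. NaBH4 reduction of 10 gives salicyl alcohol F5. Selective silylation of the primary hydroxyl group (TESCl, imidazole, –20 °C) gives benzylic triethylsilyl ether F6. Steglich esterification with 16 gives aryl ester F7, and Petasis methylenation gives enol ether F8. Swern conditions ((COCl)2, DMSO, Et3N, –78 → –30 °C) oxidise the primary triethylsilyl ether directly to aldehyde 19 under non-acidic conditions, while the secondary TBS ether stays in place.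

3. Step 14. Protic acid may promote cyclisation of the liberated phenols onto the neighbouring alkenes or ionise the allylic alcohol before both MOM groups are gone. The fallback sets out from 20 and comes back at 21 in two non-protic stages. TMSOTf with 2,2'-bipyridyl (CH2Cl2, 0 °C, then water) converts the aryl MOM ethers through silyl transfer into the free phenols and gives mono-TBS flavanone F9. Buffered fluoride (HF·pyridine, pyridine/THF, 0 °C → rt) then removes the secondary silyl ether without base-induced epimerisation at C2.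

Further compounds
F1 | step 13 | N-methoxy-4-(methoxymethoxy)-N-methyl-3,5-bis(3-methylbut-2-en-1-yl)benzamide | CON(C)C(=O)c1cc(CC=C(C)C)c(OCOC)c(CC=C(C)C)c1
F2 | step 13 | 2-chloro-1-[4-(methoxymethoxy)-3,5-bis(3-methylbut-2-en-1-yl)phenyl]ethan-1-one | ClCC(=O)c1cc(CC=C(C)C)c(OCOC)c(CC=C(C)C)c1
F3 | step 13 | (1S)-2-chloro-1-[4-(methoxymethoxy)-3,5-bis(3-methylbut-2-en-1-yl)phenyl]ethan-1-ol | O[C@@H](c1cc(CC=C(C)C)c(OCOC)c(CC=C(C)C)c1)CCl
F4 | step 13 | 3-[(2R)-2-(TBSO)-3-methylbut-3-en-1-yl]-2-{(1R)-2-chloro-1-[4-(methoxymethoxy)-3,5-bis(3-methylbut-2-en-1-yl)phenyl]ethoxy}-4-(methoxymethoxy)benzaldehyde | C=C(C)[C@H](O[Si](C)(C)C(C)(C)C)Cc1c(OCOC)ccc(C=O)c1O[C@H](c1cc(CC=C(C)C)c(OCOC)c(CC=C(C)C)c1)CCl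
F5 | step 12 | 2-[(2R)-2-(TBSO)-3-methylbut-3-en-1-yl]-6-(hydroxymethyl)-3-(methoxymethoxy)phenol | C=C(C)[C@H](O[Si](C)(C)C(C)(C)C)Cc1c(OCOC)ccc(CO)c1O
F6 | step 12 | 2-[(2R)-2-(TBSO)-3-methylbut-3-en-1-yl]-3-(methoxymethoxy)-6-[(triethylsilyloxy)methyl]phenol | C=C(C)[C@H](O[Si](C)(C)C(C)(C)C)Cc1c(OCOC)ccc(CO[Si](CC)(CC)CC)c1O
F7 | step 12 | aryl benzoate of F6 and 16 | C=C(C)[C@H](O[Si](C)(C)C(C)(C)C)Cc1c(OCOC)ccc(CO[Si](CC)(CC)CC)c1OC(=O)c1cc(CC=C(C)C)c(OCOC)c(CC=C(C)C)c1
F8 | step 12 | aryl 1-arylvinyl ether with benzylic triethylsilyl ether | C=C(C)[C@H](O[Si](C)(C)C(C)(C)C)Cc1c(OCOC)ccc(CO[Si](CC)(CC)CC)c1OC(=C)c1cc(CC=C(C)C)c(OCOC)c(CC=C(C)C)c1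
F9 | step 14 | (2S)-8-[(2R)-2-(TBSO)-3-methylbut-3-en-1-yl]-7-hydroxy-2-[4-hydroxy-3,5-bis(3-methylbut-2-en-1-yl)phenyl]chroman-4-one | C=C(C)[C@H](O[Si](C)(C)C(C)(C)C)Cc1c(O)ccc2c1O[C@H](c1cc(CC=C(C)C)c(O)c(CC=C(C)C)c1)CC2=O
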